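**Retrosynthetic overview**
- Lespeflorin B3 ⇒ open ring C at O1–C2 (inversion at C2): a trans-(2R,3S)-2,3-epoxy ketone whose 2'-OH is masked.
- Epoxy ketone ⇒ Darzens disconnection (C2–C3 and C–O together): an A-ring phenacyl chloride plus a B-ring aldehyde; no chalcone is made.
- Key operation: asymmetric phase-transfer Darzens condensation, then acid in the same flask. The oxirane forms first and the pyranone ring C second, with both stereocentres set and all protecting groups removed.
- A-ring piece: resacetophenone → double C-prenylation → bis-MOM → α-chlorination. B-ring piece: 4-hydroxybenzaldehyde → C-prenylation → MOM.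
- Ring order: rings A and B are bought; the transient oxirane and then ring C are formed in the last step.

Assumption: the cinchonidinium catalyst is taken to deliver the (2R,3S) epoxy ketone (the cinchoninium series being taken to give the mirror image); if the first run shows the opposite sense, the pseudo-enantiomeric cinchoninium salt is used instead.

**Route**

Step 1
Reactants: 1 resacetophenone (2,4-dihydroxyacetophenone)
Product: 2 diprenyl ketone 1-[2,4-dihydroxy-3,5-bis(3-methylbut-2-en-1-yl)phenyl]ethan-1-one
Conditions: prenyl bromide (2.5 equiv), 10% aq KOH, 0 °C → rt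
Reagents that add atoms: prenyl bromide (1-bromo-3-methylbut-2-ene), CC(C)=CCBr
Why: phenolate C-alkylation in water puts the prenyl groups on the only two activated ring carbons, C-3 and C-5 (each ortho to a phenoxide oxygen), while C-6 (meta to both oxygens) is left alone; no stereocentre is formed.

Step 2
Reactants: 2 diprenyl ketone
Product: 3 bis-MOM ketone 1-[2,4-bis(methoxymethoxy)-3,5-bis(3-methylbut-2-en-1-yl)phenyl]ethan-1-one
Conditions: NaH (2.5 equiv), MOMCl (2.5 equiv), DMF, 0 °C → rt
Reagents that add atoms: chloromethyl methyl ether (MOMCl), COCCl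
Why: Williamson-type O-alkylation of both sodium phenoxides (NaH is needed for the chelated 2-OH) masks the phenols for the enolate and Darzens chemistry that follows.

Step 3
Reactants: 3 bis-MOM ketone
Product: 4 chloromethyl ketone 2-chloro-1-[2,4-bis(methoxymethoxy)-3,5-bis(3-methylbut-2-en-1-yl)phenyl]ethan-1-one
Conditions: LiHMDS (1.05 equiv), THF, −78 °C; enolate added to TsCl (1.1 equiv), −78 → 0 °C
Reagents that add atoms: p-toluenesulfonyl chloride (TsCl), Cc1ccc(cc1)S(=O)(=O)Cl
Why: enolate α-halogenation with TsCl as the Cl+ donor chlorinates the methyl ketone without exposing the electron-rich prenyl alkenes to free halogen.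

Step 4
Reactants: 5 4-hydroxybenzaldehyde
Product: 6 4-hydroxy-3-(3-methylbut-2-en-1-yl)benzaldehyde
Conditions: prenyl bromide (1.1 equiv), 10% aq KOH, rt
Reagents that add atoms: prenyl bromide (1-bromo-3-methylbut-2-ene), CC(C)=CCBr
Why: phenolate C-alkylation in water goes ortho to the phenoxide because the para position carries the formyl group.

Step 5
Reactants: 6 4-hydroxy-3-(3-methylbut-2-en-1-yl)benzaldehyde
Product: 7 MOM aldehyde 4-(methoxymethoxy)-3-(3-methylbut-2-en-1-yl)benzaldehyde
Conditions: MOMCl (1.3 equiv), K2CO3, acetone, rt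
Reagents that add atoms: chloromethyl methyl ether (MOMCl), COCCl
Why: Williamson etherification gives an acetal that is stable to the basic Darzens conditions and is removed by acid together with the other two.

Step 6
Reactants: 4 chloromethyl ketone; 7 MOM aldehyde
Product: 10 Lespeflorin B3, via tris-MOM epoxy ketone 8 (not isolated), via triphenol epoxy ketone 9 (not isolated)
Conditions: N-[4-(trifluoromethyl)benzyl]cinchonidinium bromide (10 mol %), LiOH·H2O (2 equiv), n-Bu2O, 4 °C; then MeOH, conc. HCl (to ca. 1 M), 40 °C, same flask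
Reagents that add atoms: none
Why: Proposed new method: a one-flask Darzens condensation/deprotective cyclisation (closest known reaction types: the catalytic asymmetric phase-transfer Darzens reaction of phenacyl chlorides with aldehydes, and the acid cyclisation of 2'-O-protected chalcone epoxides to trans-dihydroflavonols), in which the chiral ammonium enolate of 4 adds to one face of 7 and the anti chloro-alkoxide closes by SN2 to the trans-(2R,3S) oxirane 8, setting both stereocentres, after which acid methanolysis of the MOM acetals frees the 2'-OH of 9, which opens the oxirane 6-endo at the benzylic carbon with inversion, so that C-3 keeps the R configuration of the oxirane carbon and C-2 becomes R, trans to the 3-OH.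

**Compound list**

1 | resacetophenone (2,4-dihydroxyacetophenone) | CC(=O)c1ccc(O)cc1O | starting material
2 | 1-[2,4-dihydroxy-3,5-bis(3-methylbut-2-en-1-yl)phenyl]ethan-1-one | CC(=O)c1cc(CC=C(C)C)c(O)c(CC=C(C)C)c1O | intermediate
3 | 1-[2,4-bis(methoxymethoxy)-3,5-bis(3-methylbut-2-en-1-yl)phenyl]ethan-1-one | CC(=O)c1cc(CC=C(C)C)c(OCOC)c(CC=C(C)C)c1OCOC | intermediate
4 | 2-chloro-1-[2,4-bis(methoxymethoxy)-3,5-bis(3-methylbut-2-en-1-yl)phenyl]ethan-1-one | O=C(CCl)c1cc(CC=C(C)C)c(OCOC)c(CC=C(C)C)c1OCOC | intermediate
5 | 4-hydroxybenzaldehyde | O=Cc1ccc(O)cc1 | starting material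
6 | 4-hydroxy-3-(3-methylbut-2-en-1-yl)benzaldehyde | CC(C)=CCc1cc(C=O)ccc1O | intermediate
7 | 4-(methoxymethoxy)-3-(3-methylbut-2-en-1-yl)benzaldehyde | COCOc1ccc(C=O)cc1CC=C(C)C | intermediate
8 | [2,4-bis(methoxymethoxy)-3,5-bis(3-methylbut-2-en-1-yl)phenyl]{(2R,3S)-3-[4-(methoxymethoxy)-3-(3-methylbut-2-en-1-yl)phenyl]oxiran-2-yl}methanone (trans) | O=C([C@@H]1O[C@H]1c1ccc(OCOC)c(CC=C(C)C)c1)c1cc(CC=C(C)C)c(OCOC)c(CC=C(C)C)c1OCOC | intermediate
9 | [2,4-dihydroxy-3,5-bis(3-methylbut-2-en-1-yl)phenyl]{(2R,3S)-3-[4-hydroxy-3-(3-methylbut-2-en-1-yl)phenyl]oxiran-2-yl}methanone (trans) | O=C([C@@H]1O[C@H]1c1ccc(O)c(CC=C(C)C)c1)c1cc(CC=C(C)C)c(O)c(CC=C(C)C)c1O | intermediate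
10 | Lespeflorin B3, (2R,3R)-3,7-dihydroxy-2-[4-hydroxy-3-(3-methylbut-2-en-1-yl)phenyl]-6,8-bis(3-methylbut-2-en-1-yl)chroman-4-one (2,3-trans) | CC(C)=CCc1cc([C@H]2Oc3c(cc(CC=C(C)C)c(O)c3CC=C(C)C)C(=O)[C@@H]2O)ccc1O | target

**Totals and risks**

Total step count: 6. Longest linear sequence: 4 (steps 1, 2, 3, 6).

The three steps most likely to fail:

Step 6 (Darzens/cyclisation). The electron-rich aldehyde may add slowly, the enantiomeric excess may be only moderate, and the acid stage can close ortho-prenyl phenols to chromans if it is run too hot or too long. The fallback sets out from 3 (with 7) and comes back to the route at 8. Claisen–Schmidt condensation of 3 with 7 (KOH, EtOH, rt) gives the (E)-tris-MOM chalcone F1. Juliá–Colonna epoxidation of F1 (poly-L-leucine, urea–H2O2, DBU, THF, rt) is nucleophilic, so it leaves the prenyl alkenes alone, and poly-L-leucine is known to give the (2R,3S) oxides of chalcones. It gives 8, which is now isolated and purified, and the acid stage of step 6 is then run on pure 8.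

Step 1 (double C-prenylation). The reaction gives mixtures of mono-C-, di-C- and O-prenylated products, and the yield of 2 is expected to be modest. The fallback sets out from 1 and comes back at 3. Iodination (I2, HIO3, aq EtOH) gives 1-(2,4-dihydroxy-3,5-diiodophenyl)ethan-1-one F2. NaH/MOMCl in DMF gives 1-[3,5-diiodo-2,4-bis(methoxymethoxy)phenyl]ethan-1-one F3. A double Stille coupling of F3 with tributyl(3-methylbut-2-en-1-yl)stannane (Pd(PPh3)4, DMF, 90 °C) puts both prenyl groups on defined positions and gives 3.

Step 3 (α-chlorination). Proton transfer between product and enolate can give mixtures of starting ketone, mono- and dichloro ketone. The fallback sets out from 3 and comes back at 4. The potassium enolate (KHMDS, THF, −78 °C) is hydroxylated with (camphorsulfonyl)oxaziridine to give the hydroxymethyl ketone 2-hydroxy-1-[2,4-bis(methoxymethoxy)-3,5-bis(3-methylbut-2-en-1-yl)phenyl]ethan-1-one F4. An Appel reaction on F4 (PPh3, CCl4, CH2Cl2, rt) replaces OH by Cl under neutral conditions and gives 4.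

**Further compounds**

F1 | step 6 | (E)-1-[2,4-bis(methoxymethoxy)-3,5-bis(3-methylbut-2-en-1-yl)phenyl]-3-[4-(methoxymethoxy)-3-(3-methylbut-2-en-1-yl)phenyl]prop-2-en-1-one | COCOc1ccc(/C=C/C(=O)c2cc(CC=C(C)C)c(OCOC)c(CC=C(C)C)c2OCOC)cc1CC=C(C)C
F2 | step 1 | 1-(2,4-dihydroxy-3,5-diiodophenyl)ethan-1-one | CC(=O)c1cc(I)c(O)c(I)c1O
F3 | step 1 | 1-[3,5-diiodo-2,4-bis(methoxymethoxy)phenyl]ethan-1-one | CC(=O)c1cc(I)c(OCOC)c(I)c1OCOC
F4 | step 3 | 2-hydroxy-1-[2,4-bis(methoxymethoxy)-3,5-bis(3-methylbut-2-en-1-yl)phenyl]ethan-1-one | O=C(CO)c1cc(CC=C(C)C)c(OCOC)c(CC=C(C)C)c1OCOC
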